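**Remarks on the chemistry (assumptions)**

- Structure check: the target is (2S)-5'-geranyl-5,7,2',4'-tetrahydroxyflavanone. In the 4-methoxyflavan formed by the ring-closing step, the descriptors (2S,4S) correspond to the 2,4-cis isomer, and C2 has the same spatial arrangement as in the target (ranking O1 > C1' > C3 > H in both). No structure needed correcting.
- Protecting groups: ring A keeps tert-butyldimethylsilyl ethers. Ring B is carried as triisopropylsilyl ethers, so that the ring B fragment can be built by organometallic chemistry on its final protecting groups, with no protecting-group exchange and no aldehyde. The 2'-oxygen stays masked so that it cannot bridge to C4.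
- The sense of induction of the chiral acid cannot be predicted with confidence. The acid enantiomer is chosen to deliver the 2S series.

## Structural features

Kuwanon E is a flavanone: the phloroglucinol-type ring A (5-OH, 7-OH) is fused through C4a–C8a to the dihydropyranone ring C (O1, C2, C3, C4=O), and the resorcinol-type ring B (2'-OH, 4'-OH) is attached at C2. Ring B carries at C5' an (E)-geranyl chain, a 1,5-diene with two trisubstituted alkenes, ortho to the 4'-hydroxyl. The only stereocentre is C2 (S); it is benzylic, bonded to O1, β to the C4 carbonyl, and has no stereogenic neighbour. C2 is fragile in two ways: base opens ring C by retro-oxa-Michael reaction to the 2'-hydroxychalcone, and acid can ionise the C2–O1 bond with help from the 2'- and 4'-oxygens. The chain is fragile as well: acid cyclises it onto the 4'-hydroxyl or onto itself, and electrophilic oxidants attack its alkenes and its doubly activated ArCH2–CH= position. The real difficulty is to fix the absolute configuration at C2 in a ring that can reopen, while two very electron-rich arenes and the acid-sensitive chain are present. The key step uses the fact that O1–C2 and C3–C4 of ring C map onto the heterodiene O1=C8a–C4a=C4 (an ortho-quinone methide of ring A, with C4 at the ether oxidation level) and the C2=C3 vinyl group of a ring B styrene. The polarity matches: C4 is the electrophilic terminus, and C2 is a benzylic carbon stabilised by the 2'- and 4'-oxygens.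

## Logic of the disconnections

**15 to 14.** The four phenolic O–H bonds are traced back to O–Si bonds. With all four phenols masked as silyl ethers, the last step is one fluoride cleavage and no earlier step has to tolerate free, oxidisable phenols. The forward step must not expose the chromanone to phenoxide base, since ring opening would erase C2; the fluoride is therefore buffered.

**14 to 13.** The C4 carbonyl is taken back to the C4 carbinol (C4=O to C4–OH, no skeletal bond cut). This places the ketone one mild oxidation away and makes the C4 configuration irrelevant. The oxidant must spare the chain alkenes and the silyl ethers and must not approach C2.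

**13 to 12.** The C4–OH bond is traced back to a C4–OMe bond. The methyl ether is the form in which the ring-forming step delivers C4. The forward step needs the C4–O bond to ionise without the C2–O1 bond following, and without loss of H3 to the flav-3-ene.

**12 to 10 and 7.** The O1–C2 and C3–C4 bonds of ring C are cut. This splits the molecule into its two aromatic halves, each a few steps from a commercial arene, and removes ring C and both stereocentres at once. The forward step must select one face of the cation, react at the vinyl group and not at the chain alkenes, and favour the cross-reaction over self-alkylation of ring A.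

**10 to 9 to 8.** The two acetal C–OMe bonds and two O–Si bonds are cut. The hydroxyl that must stay free as the future O1 is the chelated one, which stoichiometric silylation leaves untouched, so no separate differentiation is needed. The forward steps need a selective double silylation and a gentle acetalisation; 10 must be handled base-buffered because it ionises easily.

**7 to 6.** The aryl–vinyl bond (C1'–C2) is cut. Installing the vinyl group by cross-coupling avoids an aldehyde and an olefination. The coupling must be neutral, because aryl silyl ethers are cleaved by aqueous base and by fluoride.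

**6 to 2 and 3.** The C5'–CH2 bond of the chain is cut. Because 2 is symmetric, a single halogen–metal exchange desymmetrises it. The forward step needs one exchange only, no shift of silicon from oxygen to the carbanion, and attack at the primary carbon of 3 with the E-alkene kept.

**2 to 1.** Two O–Si bonds are cut. The bulkier silyl group is chosen to meet the demand of the previous paragraph.

## Other disconnections considered

**Alternative 1:** The cut runs through ring A (C4a–C8a, C5–C6, C7–C8), so ring A is built from three alkynes and ring C closes in the same event. In the forward step the tethered diyne A2 and tert-butoxyethyne A3 would combine under [Rh(cod)2]BF4 with BINAP (monovalent rhodium), through a rhodacyclopentadiene and insertion of A3, to give A1.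

- In its favour: C4 is already a ketone in A1, so no redox adjustment follows ring formation; on this point it is better than the chosen plan. The C2 stereocentre sits in the tether and could be set beforehand by an established acyclic method, so the ring-forming step needs no enantiocontrol; this is also a point on which it is better.
- Against it here: A2 holds an alkynyl ether of a secondary benzylic alcohol and an alkoxy ynone β to that ether oxygen. Alkynyl ethers with β-hydrogens (A3 included) fragment to ketenes on warming, the ynone is a strong Michael acceptor, and the β-alkynyloxy ketone can expel ynolate by E1cB and lose C2. The orientation of A3 on insertion (oxygen at C7, not C6) rests on a small electronic bias. The rhodium catalyst could also engage the chain alkenes. Removing the tert-butyl and methoxymethyl ethers from A1 needs strong acid, under which the chain cyclises onto the 4'-hydroxyl.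
- Comparison: the chosen plan uses rings A and B as bought, whereas this plan builds ring A, the cheapest part of the molecule, atom by atom. Both key steps are formal cycloadditions; the alternative has the more secure stereochemistry and the chosen plan the more robust substrates. Preparing A2 alone would take more steps than the whole chosen route, and the endgame is harsher.

**Alternative 2:** Only C2–C3 is cut; rings A and B are first joined through O1 as the aryl benzyl ether A5. In the forward step DDQ would abstract hydride from the benzylic CH2 of A5, and the enol acetate carbon would attack the oxocarbenium ion, paired with a chiral phosphate, to give A4 after loss of the acetyl group.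

- In its favour: A5 comes from a simple etherification of two aromatic pieces, so the route to the flavanone core is equal to or shorter than the chosen one. C4 appears directly as the ketone, which is better than the chosen plan, and the product has no ionisable C4 leaving group. C2 is set in the C–C bond-forming step.
- Against it here: the chain cannot be present, because its ArCH2–CH= position and its alkenes are sensitive to DDQ; hence the bromine at C5' of A4 and a late geranylation on a flavanone. That excludes aryllithium chemistry and leaves allyl-metal cross-couplings, with their α/γ regiochemistry problem, on a base-sensitive ketone. Hydride abstraction from an aryl benzyl ether gives a less stabilised cation than from an alkyl benzyl ether. DDQ is also the classical reagent for dehydrogenating chromanones across C2–C3, which would erase C2. The methoxymethyl ethers must finally be removed with acid in the presence of the chain.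
- Comparison: structurally it is more direct up to the core and weaker at the chain. Mechanistically both plans depend on a chiral anion steering a cation, and are equal in that uncertainty. In step count the short start is offset by the late chain installation and the acidic deprotection.

**Alternative 3:** The cut lies in ring B (C1'–C2', C2'–C3', C4'–C5'), which is assembled from acyclic parts. In the forward step irradiation of the α-diazo enone A7 would give a vinylketene by Wolff rearrangement. This would add the siloxyalkyne A8 by [2+2] cycloaddition and pass through four-electron opening of the cyclobutenone, six-electron electrocyclisation and tautomerisation to A6.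

- In its favour: the ring B pattern arises regiospecifically, with the two oxygens differentiated and the chain in place without aryl–metal chemistry. The future C2 could come from an established asymmetric aldol or β-keto ester reduction, so on certainty of absolute configuration it is better than the chosen plan.
- Against it here: the diazo carbon of A7 is flanked by the allylic CH2 of the chain, so 1,2-hydrogen shift and intramolecular cyclopropanation compete with the Wolff rearrangement, and the ketene can add to the chain alkenes. The benzannulation needs heat, and A6, a benzylic silyl ether with a free ortho hydroxyl and a β-ester, can lose silanol to an ortho-quinone methide or to the conjugated ester, either of which destroys C2. After A6, ring A must still be attached and ring C closed, which takes several further steps.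
- Comparison: this plan spends its key step on a ring that resorcinol provides for nothing, whereas the chosen plan spends it on ring C, the only ring that must be made. Its pericyclic cascade is elegant but fits the chain poorly. Its step count would be the highest of the four plans.

Key step: step 6

Step 1
Reactants: 1 4,6-dibromoresorcinol (4,6-dibromobenzene-1,3-diol)
Product: 2 1,5-dibromo-2,4-bis(triisopropylsilyloxy)benzene
Conditions: TIPSCl (2.4 equiv), imidazole (5 equiv), DMF, rt → 40 °C
Reagents that add atoms: triisopropylsilyl chloride, `CC(C)[Si](Cl)(C(C)C)C(C)C`
Why: Both phenols are silylated through the N-silylimidazolium species; gentle warming completes the second silylation next to bromine. The triisopropylsilyl group is chosen because it resists the anionic oxygen-to-carbon silyl shift that threatens step 2.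

Step 2
Reactants: 2 1,5-dibromo-2,4-bis(triisopropylsilyloxy)benzene; 3 geranyl bromide [(2E)-1-bromo-3,7-dimethylocta-2,6-diene]
Product: 6 1-bromo-5-[(2E)-3,7-dimethylocta-2,6-dien-1-yl]-2,4-bis(triisopropylsilyloxy)benzene, via aryllithium 4 (not isolated), via arylcopper 5 (not isolated)
Conditions: n-BuLi (1.05 equiv), THF, −78 °C; CuBr·SMe2 (1.1 equiv), −78 °C; then 3 (1.2 equiv), −78 → 0 °C
Reagents that add atoms: none
Why: Bromine–lithium exchange is fast at −78 °C and stops after one bromine, because aryllithium 4 is a poor partner for a second exchange; immediate transmetalation to arylcopper 5 removes the carbanion character that would drive silyl migration. The arylcopper then displaces bromide at the primary allylic carbon of 3 (copper-mediated SN2 allylic substitution), which keeps the E-alkene and gives the linear chain.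

Step 3
Reactants: 6 1-bromo-5-[(2E)-3,7-dimethylocta-2,6-dien-1-yl]-2,4-bis(triisopropylsilyloxy)benzene
Product: 7 1-ethenyl-5-[(2E)-3,7-dimethylocta-2,6-dien-1-yl]-2,4-bis(triisopropylsilyloxy)benzene
Conditions: CH2=CHSnBu3 (1.3 equiv), Pd(PPh3)4 (5 mol %), BHT (cat.), toluene, 100 °C
Reagents that add atoms: tributyl(vinyl)stannane, `C=C[Sn](CCCC)(CCCC)CCCC`
Why: Stille coupling: oxidative addition of zerovalent palladium into the C–Br bond, vinyl transfer from tin and reductive elimination. The conditions are neutral and free of fluoride and aqueous base, so the aryl silyl ethers survive, and the chain (meta to the palladium-bearing carbon) cannot undergo an intramolecular Heck reaction.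

Step 4
Reactants: 8 2,4,6-trihydroxybenzaldehyde
Product: 9 2-hydroxy-4,6-bis(tert-butyldimethylsilyloxy)benzaldehyde
Conditions: TBSCl (2.1 equiv), imidazole (4.5 equiv), DMF, 0 °C
Reagents that add atoms: tert-butyldimethylsilyl chloride, `CC(C)(C)[Si](C)(C)Cl`
Why: Chelation-controlled selective silylation: the para hydroxyl and one ortho hydroxyl react, whereas the remaining ortho hydroxyl is held in a hydrogen bond to the formyl oxygen and is silylated much more slowly with two equivalents at 0 °C. This free hydroxyl is the one that becomes O1.

Step 5
Reactants: 9 2-hydroxy-4,6-bis(tert-butyldimethylsilyloxy)benzaldehyde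
Product: 10 2-(dimethoxymethyl)-3,5-bis(tert-butyldimethylsilyloxy)phenol
Conditions: HC(OMe)3 (5 equiv), PPTS (5 mol %), MeOH, rt; Et3N quench, concentrate, use at once without chromatography on acidic silica
Reagents that add atoms: trimethyl orthoformate, `COC(OC)OC`
Why: Acid-catalysed acetalisation, driven to completion because the orthoformate consumes the water formed and ends as methyl formate. The weak pyridinium acid and the triethylamine quench keep the aryl silyl ethers and the ionisation-prone acetal intact.

Step 6
Reactants: 10 2-(dimethoxymethyl)-3,5-bis(tert-butyldimethylsilyloxy)phenol; 7 1-ethenyl-5-[(2E)-3,7-dimethylocta-2,6-dien-1-yl]-2,4-bis(triisopropylsilyloxy)benzene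
Product: 12 (2S,4S)-5,7-bis(tert-butyldimethylsilyloxy)-5'-geranyl-4-methoxy-2',4'-bis(triisopropylsilyloxy)flavan (2,4-cis), via oxocarbenium ion 11 (not isolated)
Conditions: TRIP [3,3'-bis(2,4,6-triisopropylphenyl)-1,1'-binaphthyl-2,2'-diyl hydrogen phosphate] (10 mol %, antipode chosen for (2S,4S)-12), 5 Å MS, toluene, −40 → −20 °C, 10 added slowly to 7 (1.3 equiv); Et3N quench
Reagents that add atoms: none
Why: The phosphoric acid protonates one methoxy group of 10, and loss of methanol (taken up by the sieves) gives ion pair 11, an O-methyl oxocarbenium ion that is equally the O-protonated 4-methoxy ortho-quinone methide of ring A, with the chiral phosphate hydrogen-bonded to the phenolic OH. The CH2 terminus of styrene 7 attacks the electrophilic carbon (future C4) to form C3–C4, and the developing benzylic cation, stabilised by the ortho and para silyloxy groups, is captured by the phenolic oxygen to form O1–C2, an asynchronous inverse-electron-demand oxa-Diels–Alder reaction. The closest known reactions are the acid-promoted cycloadditions of salicylaldehyde acetals with styrenes, which give 2,4-cis-4-alkoxyflavans, and the chiral phosphoric acid-controlled [4+2] cycloadditions of ortho-quinone methides; the present case applies the second kind of control to the first kind of substrate, which is an extension of both. Ring C closes in a [4π+2π] mode, the heterodiene O1=C8a–C4a=C4 adding across C2=C3 through a half-chair transition state. C4 is set by the face of the cation that the bound phosphate leaves open; C2 follows from C4 because the ring should close with the aryl group pseudo-equatorial and cis to the methoxy group, and the antipode of the acid is chosen so that C2 is S (to be judged at 14). The step needs chemoselectivity for the styrene over the two trisubstituted chain alkenes, which the donor-conjugated vinyl group secures by its far higher nucleophilicity; regioselectivity, which the polarisation of both partners dictates; and suppression of self-alkylation of ring A, which the flanking silyl ethers and the slow addition of 10 should provide.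

Step 7
Reactants: 12 (2S,4S)-5,7-bis(tert-butyldimethylsilyloxy)-5'-geranyl-4-methoxy-2',4'-bis(triisopropylsilyloxy)flavan
Product: 13 (2S)-5,7-bis(tert-butyldimethylsilyloxy)-5'-geranyl-2',4'-bis(triisopropylsilyloxy)flavan-4-ol (C4 as a mixture of epimers, the 2,4-cis isomer expected to predominate)
Conditions: PPTS (20 mol %), acetone/H2O (5:1), rt
Reagents that add atoms: water, `O`
Why: SN1 solvolysis: the C4–OMe bond ionises readily because the cation is benzylic to the trioxygenated ring A, and the large excess of water drives the exchange to the carbinol by mass action. Both C4 epimers are acceptable since C4 becomes sp2 in the next step; the acid is kept weak so that C2–O1, the chain and the aryl silyl ethers are not affected.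

Step 8
Reactants: 13 (2S)-5,7-bis(tert-butyldimethylsilyloxy)-5'-geranyl-2',4'-bis(triisopropylsilyloxy)flavan-4-ol
Product: 14 (2S)-5,7-bis(tert-butyldimethylsilyloxy)-5'-geranyl-2',4'-bis(triisopropylsilyloxy)flavanone
Conditions: Dess–Martin periodinane (1.5 equiv), NaHCO3, CH2Cl2, 0 °C → rt
Reagents that add atoms: none
Why: Dess–Martin oxidation of the secondary benzylic alcohol by ligand exchange at iodine and intramolecular proton abstraction. The buffered reagent is neutral, does not touch trisubstituted alkenes or silyl ethers, and removes the C4 stereocentre without approaching C2.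

Step 9
Reactants: 14 (2S)-5,7-bis(tert-butyldimethylsilyloxy)-5'-geranyl-2',4'-bis(triisopropylsilyloxy)flavanone
Product: 15 kuwanon E [(2S)-5'-geranyl-5,7,2',4'-tetrahydroxyflavanone]
Conditions: TBAF (6 equiv), AcOH (6 equiv), THF, 0 °C → rt
Reagents that add atoms: none
Why: Fluoride cleaves all four aryl silyl ethers (strong Si–F bond, phenoxide as leaving group). Acetic acid protonates each phenoxide as it forms, so the chromanone is never exposed to base, and the retro-oxa-Michael opening to the chalcone, by which C2 would racemise, is suppressed; the chain is inert to these conditions.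

**Compound list**

```
1 | 4,6-dibromoresorcinol | Oc1cc(O)c(Br)cc1Br | starting material
2 | 1,5-dibromo-2,4-bis(triisopropylsilyloxy)benzene | Brc1cc(Br)c(O[Si](C(C)C)(C(C)C)C(C)C)cc1O[Si](C(C)C)(C(C)C)C(C)C | intermediate
3 | geranyl bromide, (2E)-1-bromo-3,7-dimethylocta-2,6-diene | CC(C)=CCC/C(C)=C/CBr | starting material
4 | [5-bromo-2,4-bis(triisopropylsilyloxy)phenyl]lithium | [Li]c1cc(Br)c(O[Si](C(C)C)(C(C)C)C(C)C)cc1O[Si](C(C)C)(C(C)C)C(C)C | intermediate (not isolated)
5 | [5-bromo-2,4-bis(triisopropylsilyloxy)phenyl]copper (monovalent copper) | [Cu]c1cc(Br)c(O[Si](C(C)C)(C(C)C)C(C)C)cc1O[Si](C(C)C)(C(C)C)C(C)C | intermediate (not isolated)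
6 | 1-bromo-5-[(2E)-3,7-dimethylocta-2,6-dien-1-yl]-2,4-bis(triisopropylsilyloxy)benzene | CC(C)=CCC/C(C)=C/Cc1cc(Br)c(O[Si](C(C)C)(C(C)C)C(C)C)cc1O[Si](C(C)C)(C(C)C)C(C)C | intermediate
7 | 1-ethenyl-5-[(2E)-3,7-dimethylocta-2,6-dien-1-yl]-2,4-bis(triisopropylsilyloxy)benzene | CC(C)=CCC/C(C)=C/Cc1cc(C=C)c(O[Si](C(C)C)(C(C)C)C(C)C)cc1O[Si](C(C)C)(C(C)C)C(C)C | intermediate
8 | 2,4,6-trihydroxybenzaldehyde | O=Cc1c(O)cc(O)cc1O | starting material
9 | 2-hydroxy-4,6-bis(tert-butyldimethylsilyloxy)benzaldehyde | O=Cc1c(O)cc(O[Si](C)(C)C(C)(C)C)cc1O[Si](C)(C)C(C)(C)C | intermediate
10 | 2-(dimethoxymethyl)-3,5-bis(tert-butyldimethylsilyloxy)phenol | COC(OC)c1c(O)cc(O[Si](C)(C)C(C)(C)C)cc1O[Si](C)(C)C(C)(C)C | intermediate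
11 | [2-hydroxy-4,6-bis(tert-butyldimethylsilyloxy)phenyl](methoxy)methylium ion (O-protonated 4-methoxy ortho-quinone methide, paired with the chiral phosphate) | C[O+]=Cc1c(O)cc(O[Si](C)(C)C(C)(C)C)cc1O[Si](C)(C)C(C)(C)C | intermediate (not isolated)
12 | (2S,4S)-5,7-bis(tert-butyldimethylsilyloxy)-5'-geranyl-4-methoxy-2',4'-bis(triisopropylsilyloxy)flavan (2,4-cis) | CC(C)=CCC/C(C)=C/Cc1cc([C@@H]2C[C@H](OC)c3c(O[Si](C)(C)C(C)(C)C)cc(O[Si](C)(C)C(C)(C)C)cc3O2)c(O[Si](C(C)C)(C(C)C)C(C)C)cc1O[Si](C(C)C)(C(C)C)C(C)C | intermediate
13 | (2S)-5,7-bis(tert-butyldimethylsilyloxy)-5'-geranyl-2',4'-bis(triisopropylsilyloxy)flavan-4-ol (C4 epimers) | CC(C)=CCC/C(C)=C/Cc1cc([C@@H]2CC(O)c3c(O[Si](C)(C)C(C)(C)C)cc(O[Si](C)(C)C(C)(C)C)cc3O2)c(O[Si](C(C)C)(C(C)C)C(C)C)cc1O[Si](C(C)C)(C(C)C)C(C)C | intermediate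
14 | (2S)-5,7-bis(tert-butyldimethylsilyloxy)-5'-geranyl-2',4'-bis(triisopropylsilyloxy)flavanone | CC(C)=CCC/C(C)=C/Cc1cc([C@@H]2CC(=O)c3c(O[Si](C)(C)C(C)(C)C)cc(O[Si](C)(C)C(C)(C)C)cc3O2)c(O[Si](C(C)C)(C(C)C)C(C)C)cc1O[Si](C(C)C)(C(C)C)C(C)C | intermediate
15 | kuwanon E, (2S)-5'-geranyl-5,7,2',4'-tetrahydroxyflavanone | CC(C)=CCC/C(C)=C/Cc1cc([C@@H]2CC(=O)c3c(O)cc(O)cc3O2)c(O)cc1O | target
```

**Step count and risk**

Total step count: 9. Longest linear sequence: 7 steps (steps 1, 2, 3, 6, 7, 8, 9); the ring A branch (steps 4 and 5) joins at step 6.

Least certain steps:

- **Step 6 (key step).** Several processes may go wrong.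
  - Facial discrimination may be poor, because only the cation is anchored to the phosphate and the styrene carries no hydrogen-bond donor.
  - The course may be stepwise with a long-lived benzylic cation, so that ring closure gives both C2 epimers. The peri 5-silyloxy group favours a pseudo-axial 4-methoxy group and may erode the cis preference. Because C4 is erased later, C2 epimers that share one C4 configuration end as opposite enantiomers of 14.
  - The C2–O1 or C4–OMe bond may re-ionise under the acid.
  - Ring A may be alkylated by the cation, and the styrene may oligomerise under acid.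
  - The ortho triisopropylsilyl ether may retard the reaction sterically.
  
  The enantiomeric purity would therefore be read at 14, where C2 is the only stereocentre. Fallback, setting out from 10 and 7: the cycloaddition is run with an achiral acid, (PhO)2P(O)OH, to give the racemic cis-4-methoxyflavan F1. The conditions of steps 7 and 8 then give the racemic flavan-4-ol F2 and the racemic flavanone F3. F3 is resolved kinetically by asymmetric transfer hydrogenation with RuCl(p-cymene)[(R,R)-TsDPEN] (divalent ruthenium) in HCO2H/Et3N. By analogy with aryl ketones, the (R)-ketone is expected to be reduced faster to the (2R,4R)-cis-flavan-4-ol F4, leaving the (S)-ketone, which is 14; the route is rejoined there. The ligand antipode would be chosen accordingly.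

- **Step 2.** The ortho-lithiated silyl ether may undergo anionic 1,3 oxygen-to-carbon silyl migration before transmetalation. Both bromines may exchange. Attack at the γ-carbon of 3 would give the branched isomer, and allyl–copper equilibration could erode the E geometry. Fallback, setting out from 1: protection with MOMCl/i-Pr2NEt gives 1,5-dibromo-2,4-bis(methoxymethoxy)benzene F5, whose ortho-lithiated form is chelated and cannot migrate. The same exchange, copper transmetalation and reaction with 3 give 1-bromo-5-geranyl-2,4-bis(methoxymethoxy)benzene F6. Dilute HCl in MeOH at rt gives 4-bromo-6-geranylbenzene-1,3-diol F7, and TIPSCl/imidazole returns to the route at 6.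

- **Step 7.** The C4 cation may lose H3 to give the flav-3-ene and not be captured by water. The C2–O1 bond may ionise, with loss of configurational integrity, and silyl groups may be partly lost. Fallback, setting out from 12: the benzylic methyl ether is cleaved oxidatively with DDQ in CH2Cl2/pH 7 buffer (hydride abstraction from C4–H, capture of the oxocarbenium ion by water, collapse of the hemiketal). This gives 14 directly and bypasses 13; no new compound is made (F0).

- **Step 5.** The acetal may ionise on concentration or on contact with silica and condense with itself through the ortho-quinone methide. Conversion of the chelated aldehyde may be incomplete. Fallback, setting out from 9: the acetal is not isolated; 9, HC(OMe)3 and 7 are combined with the acid in one flask (three-component variant), so that 10 forms and is consumed in situ. The route is rejoined at 12; no new compound is made (F0).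

- **Step 3.** Oxidative addition into the electron-rich, hindered C–Br bond may be slow, giving protodebromination, and the product styrene may polymerise thermally. Fallback, setting out from 6: bromine–lithium exchange (t-BuLi, 2 equiv, Et2O, −78 °C) and formylation with DMF give 5-geranyl-2,4-bis(triisopropylsilyloxy)benzaldehyde F8. Wittig methylenation (Ph3PCH3Br, KN(SiMe3)2, THF, 0 °C) returns to the route at 7.

**Further compounds**

```
F1 | step 6 | rac-(2S*,4S*)-5,7-bis(tert-butyldimethylsilyloxy)-5'-geranyl-4-methoxy-2',4'-bis(triisopropylsilyloxy)flavan (racemate, relative configuration drawn) | CC(C)=CCC/C(C)=C/Cc1cc([C@@H]2C[C@H](OC)c3c(O[Si](C)(C)C(C)(C)C)cc(O[Si](C)(C)C(C)(C)C)cc3O2)c(O[Si](C(C)C)(C(C)C)C(C)C)cc1O[Si](C(C)C)(C(C)C)C(C)C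
F2 | step 6 | racemic 5,7-bis(tert-butyldimethylsilyloxy)-5'-geranyl-2',4'-bis(triisopropylsilyloxy)flavan-4-ol (C4 epimers) | CC(C)=CCC/C(C)=C/Cc1cc(C2CC(O)c3c(O[Si](C)(C)C(C)(C)C)cc(O[Si](C)(C)C(C)(C)C)cc3O2)c(O[Si](C(C)C)(C(C)C)C(C)C)cc1O[Si](C(C)C)(C(C)C)C(C)C
F3 | step 6 | racemic 5,7-bis(tert-butyldimethylsilyloxy)-5'-geranyl-2',4'-bis(triisopropylsilyloxy)flavanone | CC(C)=CCC/C(C)=C/Cc1cc(C2CC(=O)c3c(O[Si](C)(C)C(C)(C)C)cc(O[Si](C)(C)C(C)(C)C)cc3O2)c(O[Si](C(C)C)(C(C)C)C(C)C)cc1O[Si](C(C)C)(C(C)C)C(C)C
F4 | step 6 | (2R,4R)-5,7-bis(tert-butyldimethylsilyloxy)-5'-geranyl-2',4'-bis(triisopropylsilyloxy)flavan-4-ol (2,4-cis) | CC(C)=CCC/C(C)=C/Cc1cc([C@H]2C[C@@H](O)c3c(O[Si](C)(C)C(C)(C)C)cc(O[Si](C)(C)C(C)(C)C)cc3O2)c(O[Si](C(C)C)(C(C)C)C(C)C)cc1O[Si](C(C)C)(C(C)C)C(C)C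
F5 | step 2 | 1,5-dibromo-2,4-bis(methoxymethoxy)benzene | COCOc1cc(OCOC)c(Br)cc1Br
F6 | step 2 | 1-bromo-5-[(2E)-3,7-dimethylocta-2,6-dien-1-yl]-2,4-bis(methoxymethoxy)benzene | CC(C)=CCC/C(C)=C/Cc1cc(Br)c(OCOC)cc1OCOC
F7 | step 2 | 4-bromo-6-[(2E)-3,7-dimethylocta-2,6-dien-1-yl]benzene-1,3-diol | CC(C)=CCC/C(C)=C/Cc1cc(Br)c(O)cc1O
F0 | step 7 | none | none
F0 | step 5 | none | none
F8 | step 3 | 5-[(2E)-3,7-dimethylocta-2,6-dien-1-yl]-2,4-bis(triisopropylsilyloxy)benzaldehyde | CC(C)=CCC/C(C)=C/Cc1cc(C=O)c(O[Si](C(C)C)(C(C)C)C(C)C)cc1O[Si](C(C)C)(C(C)C)C(C)C
A1 | alternative 1 | (S)-5,7-di-O-tert-butyl-2',4'-bis-O-(methoxymethyl)kuwanon E | CC(C)=CCC/C(C)=C/Cc1cc([C@@H]2CC(=O)c3c(OC(C)(C)C)cc(OC(C)(C)C)cc3O2)c(OCOC)cc1OCOC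
A2 | alternative 1 | (5S)-1-tert-butoxy-5-(ethynyloxy)-5-[5-geranyl-2,4-bis(methoxymethoxy)phenyl]pent-1-yn-3-one | CC(C)=CCC/C(C)=C/Cc1cc([C@@H](OC#C)CC(=O)C#COC(C)(C)C)c(OCOC)cc1OCOC
A3 | alternative 1 | tert-butoxyethyne | C#COC(C)(C)C
A4 | alternative 2 | (S)-5'-bromo-5,7,2',4'-tetrakis(methoxymethoxy)flavanone | Brc1cc([C@@H]2CC(=O)c3c(OCOC)cc(OCOC)cc3O2)c(OCOC)cc1OCOC
A5 | alternative 2 | 1-{2-[(5-bromo-2,4-bis(methoxymethoxy)phenyl)methoxy]-4,6-bis(methoxymethoxy)phenyl}ethenyl acetate | C=C(OC(C)=O)c1c(OCOC)cc(OCOC)cc1OCc1cc(Br)c(OCOC)cc1OCOC
A6 | alternative 3 | methyl (3S)-3-(tert-butyldimethylsilyloxy)-3-[5-geranyl-2-hydroxy-4-(triisopropylsilyloxy)phenyl]propanoate | CC(C)=CCC/C(C)=C/Cc1cc([C@@H](O[Si](C)(C)C(C)(C)C)CC(=O)OC)c(O)cc1O[Si](C(C)C)(C(C)C)C(C)C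
A7 | alternative 3 | methyl (3S,4E,9E)-3-(tert-butyldimethylsilyloxy)-7-diazo-10,14-dimethyl-6-oxopentadeca-4,9,13-trienoate | CC(C)=CCC/C(C)=C/CC(=[N+]=[N-])C(=O)/C=C/[C@@H](O[Si](C)(C)C(C)(C)C)CC(=O)OC
A8 | alternative 3 | (triisopropylsilyloxy)ethyne | C#CO[Si](C(C)C)(C(C)C)C(C)C
```
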